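Minutes of a meeting on one flask.

| flask | substrate | partner | catalyst | remark | time |
|---|---|---|---|---|---|
| grey | 0.25 M | 1.8 equiv | 2.8 mol% | run made earlier |  |
| blue | 1 M | 1.8 equiv | 2.8 mol% | run made earlier |  |
| flask | 0.50 M | 1.80 equiv | 2.8 mol% |  | 5.0 d |

| run | time / d | product / % | substrate / % |
|---|---|---|---|
| grey | 0.0625 | 5 | 93 |
| grey | 0.333 | 11 | 88 |
| grey | 1.25 | 10 | 87 |
| grey | 6.00 | 3 | 97 |
| blue | 0.0625 | 55 | 45 |
| blue | 0.333 | 61 | 38 |
| blue | 1.25 | 39 | 61 |
| blue | 6.00 | 5 | 97 |

(readings scatter by 1.5 percentage points)

- time up to 5.0 d at which product stands highest
- the amount of product, in percent of the substrate charged, at that time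

Noted first: by 6.00 d the substrate is back at 97% in the grey run and 97% in the blue run, so the product does not last. The forecaster held that “the partner is slowly consumed by a side reaction, pulling the equilibrium back”, and proposed a peak of 29% at 0.2 d.

I argued for a race. Partner either enters product or goes down the side path, so the peak product over the partner charge not in product, taken as lost to that path and both in equivalents, gives a capture ratio, a selectivity factor. I assumed capture follows [substrate][catalyst] and loss follows neither. So at this loading I divided the ratio by the starting concentration squared and by the mean of the substrate share at start and at peak.

The grey peak reading of 11% gives 1.10 /M², the capture constant. The blue reading of 61% gives 0.738 /M², which is lower. I kept the grey value, because the grey product share is smaller and the substrate correction weighs least there.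

For the flask, undiminished substrate gives 38.9%. Putting that back to thin the substrate gives 32.7%, above the forecast. On time I offered nothing beyond this: both runs read highest at 0.333 d.

The flask stands highest at 0.265 d, with 32.8% product.

    substrate + partner + catalyst ⇌ product + catalyst, rate k1*[substrate]*[partner]*[catalyst] forward; the back reaction follows from the equilibrium constant (K = 14.6 /M, k = 19.9 /M²/h)
    partner → decomposed reagent (k = 0.442 /h)

At 0.265 d the flask holds 3.72% of its partner charge. Its peak, put through the same ratio, gives a capture constant of 1.07 /M², against 1.10 /M² from the grey run. A further flask, like this one but with 3.10 equiv of partner, gets 67.0% on the first round from 1.10 /M². The second round gives 48.0%, and that flask's simulated best is 49.9%.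

(All runs are calculated with constants of no real substance, noise included.)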